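(The numbers in the tables were computed on assumed constants; noise was put on by code.)

Slowness was what I had to hand over: in the epsilon run starting material read 0.2% at 15.0 h, yet product was still rising at 30.0 h.

| flask | solid substrate | remark | time |
|---|---|---|---|
| epsilon | 0.10 M | run made earlier |  |
| zeta | 0.15 M | run made earlier |  |
| flask | 0.20 M |  | 40 h |

| run | time / h | product / % | starting material / % |
|---|---|---|---|
| epsilon | 5.00 | 0 | 17.5 |
| epsilon | 10.0 | 0.5 | 2.4 |
| epsilon | 15.0 | 1.5 | 0.2 |
| epsilon | 20.0 | 3.3 | 0.2 |
| epsilon | 25.0 | 5.9 | 0 |
| epsilon | 30.0 | 8.9 | 0.1 |
| zeta | 5.00 | 0 | 23.8 |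
| zeta | 10.0 | 1.0 | 2.7 |
| zeta | 15.0 | 2.0 | 0.3 |
| zeta | 20.0 | 3.3 | 0 |
| zeta | 25.0 | 5.9 | 0.1 |
| zeta | 30.0 | 8.4 | 0 |

(standard deviation of a reading: 0.3 percentage points)

1. amount of product at 40 h, in percent of the solid substrate charged
2. concentration of starting material in solution at 40 h, in percent of saturation

- as a solid, counted per litre of solution: solid substrate
- at the start none of the solid substrate is in solution
- starting material is what solid substrate becomes in solution
- starting material means what is dissolved; the solid is not counted in it

My note for the bench said this. Both runs read alike as percent of charge, 8.9% and 8.4% at 30.0 h, a gap of 0.5 percentage points against a scatter of 0.3 points per reading, so I took the late steps as first order, with loading cancelling. The half-life of starting material read from epsilon, 1.74 h, was far shorter than 40 h, so I expected saturation near zero at the end. At 20.0 h epsilon showed 3.3% product, leaving 96.5% unread, which I took for unseen material in a resting state: don't stop the flask.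

In the epsilon run the square root of product climbed nearly straight. From the mean of both runs, 8.65% at 30.0 h, I carried the root rate, the hourly gain in the square root of the product fraction: 0.0112 /h. Held straight, it gave me 16.5%.

The forecast gave 16% (13.5% to 18.5%) and 0% of saturation, lower than mine, allowing “slight slowing”.

The flask gave 14.7% and 0% of saturation, with intermediate B holding 57.9%.

    intermediate A → intermediate B (k = 0.345 /h)
    starting material → intermediate A (k = 0.436 /h)
    intermediate B → intermediate C (k = 0.0168 /h)
    intermediate C → product (k = 0.0256 /h)
    solid substrate ⇌ starting material, rate k5*(cs5 - [starting material]) while solid is left; crystals form when [starting material] > cs5 (solubility = 0.180 M, k = 0.353 /h)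

From 3.09% at 20.0 h to that result, the flask's root rate averaged 0.0104 /h, less than my 0.0112 /h, and my line ended 1.8 points high.

For the same charge stopped at 15 h, the root rate, run back from the epsilon reading at 20.0 h, gave 1.58%. That flask held 1.37%.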